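## Retrosynthetic overview

1. Isocupressic acid 1 supplies all 20 skeletal carbons, the (E)-13-alkene and C4, C5, C9 and C10. No ring is formed: rings A and B arrive together as its trans-decalin.
2. C19 disconnection: the CO2H of 1 becomes CH2OH (agathadiol 2), then both primary alcohols are acetylated (diacetate 3). The C15 acetate also deactivates the 13-alkene electronically.
3. Key disconnection C7–O: an electrochemical, SeO2-catalysed allylic C–H hydroxylation of 3 (through 4 and 5) gives the 7α-alcohol 6. The decalin controls this one new stereocentre.
4. Last disconnection, the C15 O–acetyl bond: site-selective methanolysis of 6 gives target 7.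

Assumption: isocupressic acid 1, a catalogue natural product making up roughly one per cent of the dry mass of Pinus ponderosa needles, is taken as the commercial, inexpensive chiral-pool labdane.

## Route

Labdane numbering is used. The series is normal: 5α-H, 9α-H, 10β-CH3, and C19 is the 4β (axial) carbon.

Step 1
Reactants: 1 isocupressic acid, (13E)-15-hydroxylabda-8(17),13-dien-19-oic acid, (4S,5R,9S,10R)
Product: 2 agathadiol, (13E)-labda-8(17),13-diene-15,19-diol
Conditions: LiAlH4 (4 equiv), THF, 0 °C to reflux, 12 h; then H2O, 15 % aq NaOH, H2O
Reagents that add atoms: none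
Why: This is a LiAlH4 reduction of a carboxylic acid; the hindered axial C19 carboxylate is still reduced in refluxing THF, the isolated alkenes and the allylic alkoxide are inert to hydride, and C4, C5, C9 and C10 pass through unchanged.

Step 2
Reactants: 2 agathadiol
Product: 3 agathadiol 15,19-diacetate
Conditions: Ac2O (4 equiv), pyridine, 4-(dimethylamino)pyridine (10 mol %), CH2Cl2, rt, 12 h
Reagents that add atoms: acetic anhydride, CC(=O)OC(C)=O
Why: Nucleophilic-catalysed acylation with 4-(dimethylamino)pyridine is strong enough for the neopentyl axial C19–OH as well as the allylic C15–OH, the C15 acetate lowers the nucleophilicity of the 13-alkene for the next step, and no stereocentre is touched.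

Step 3
Reactants: 3 agathadiol 15,19-diacetate
Product: 6 7α-hydroxyagathadiol 15,19-diacetate, via allylseleninic acid 4 (not isolated), via allyl selenoxylate 5 (not isolated)
Conditions: SeO2 (20 mol %), (4-BrC6H4)3N (5 mol %), H2O (10 equiv), nBu4NBF4 (0.1 mol/L), MeCN/t-BuOH 1:1, 40 °C; Nafion-divided cell, graphite-felt anode held at +1.1 volt vs Ag/AgCl, Pt cathode in nBu4NBF4/AcOH–MeCN; 2.1 F/mol
Reagents that add atoms: water, O; selenium dioxide (catalytic oxygen carrier), O=[Se]=O
Why: Proposed new method: an anodically driven, SeO2-catalysed allylic C–H hydroxylation with water as the oxygen source and H2 leaving at the cathode; selenous acid (tetravalent selenium) bonds to the open C17 terminus of the 8(17)-alkene in an ene reaction that removes the stereoelectronically aligned axial 7α-H (4), a [2,3]-sigmatropic shift returns oxygen to C7 on the same α face and restores the exocyclic methylene (5), hydrolysis frees 6 and divalent selenium, and the aminium mediator made at the anode (more than 0.7 volt below the oxidation of either alkene) returns it to tetravalent selenium before it drops out as elemental selenium; the β face is screened by the C10 methyl and the C9 chain, the tertiary 9-H is disfavoured (CH2 > CH), the 13-alkene is deactivated by its allylic acetate, protons cross the membrane so the anolyte stays only mildly acidic, and the charge passed caps the oxidant short of the 7-enone; the closest known reaction type is the Riley/Sharpless SeO2–t-BuOOH allylic hydroxylation, and the electrochemical turnover of SeO2 is the part not yet shown.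

Step 4
Reactants: 6 7α-hydroxyagathadiol 15,19-diacetate
Product: 7 target, (13E)-19-acetoxylabda-8(17),13-diene-7α,15-diol, (4S,5R,7R,9R,10S)
Conditions: K2CO3 (0.2 equiv), MeOH, 0 °C, 1–2 h, quenched (AcOH) when 6 is consumed
Reagents that add atoms: none
Why: This is a Zemplén-type base-catalysed transesterification under kinetic control; the open primary allylic C15 acetate is methanolysed far faster than the neopentyl axial C19 acetate wedged between quaternary C4 and the C10 methyl, the 7α-OH lies on the opposite face so no acyl migration can occur, and no stereocentre is touched.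

## Compound list

1 | isocupressic acid, (13E)-15-hydroxylabda-8(17),13-dien-19-oic acid | C=C1CC[C@H]2[C@@](C)(C(=O)O)CCC[C@]2(C)[C@H]1CC/C(C)=C/CO | starting material
2 | agathadiol, (13E)-labda-8(17),13-diene-15,19-diol | C=C1CC[C@H]2[C@@](C)(CO)CCC[C@]2(C)[C@H]1CC/C(C)=C/CO | intermediate
3 | agathadiol 15,19-diacetate | C=C1CC[C@H]2[C@@](C)(COC(C)=O)CCC[C@]2(C)[C@H]1CC/C(C)=C/COC(C)=O | intermediate
4 | allylseleninic acid: 15,19-diacetoxylabda-7,13E-dien-17-ylseleninic acid (ene adduct, not isolated) | O[Se](=O)CC1=CC[C@H]2[C@@](C)(COC(C)=O)CCC[C@]2(C)[C@H]1CC/C(C)=C/COC(C)=O | intermediate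
5 | allyl selenoxylate: 7α-O–Se–OH ester of divalent selenium, 8(17)-methylene restored (not isolated) | C=C1[C@H](O[Se]O)C[C@H]2[C@@](C)(COC(C)=O)CCC[C@]2(C)[C@H]1CC/C(C)=C/COC(C)=O | intermediate
6 | 7α-hydroxyagathadiol 15,19-diacetate (axial 7α-OH) | C=C1[C@H](O)C[C@H]2[C@@](C)(COC(C)=O)CCC[C@]2(C)[C@H]1CC/C(C)=C/COC(C)=O | intermediate
7 | (13E)-19-acetoxylabda-8(17),13-diene-7α,15-diol (CNP0209062.1) | C=C1[C@H](O)C[C@H]2[C@@](C)(COC(C)=O)CCC[C@]2(C)[C@H]1CC/C(C)=C/CO | target

## Totals and risks

Total step count: 4. Longest linear sequence: 4.

Most at risk is step 3, the new electrolysis. Reduced selenium may fall out as red elemental selenium faster than the mediator re-oxidises it, and oxidation at C12/C16 or to the 7-enone may appear. The fallback uses known chemistry. It leaves electrochemistry and the water-fed catalytic loop and uses the established thermal, peroxide-driven allylic hydroxylation: SeO2 (0.5 equiv), t-BuOOH (2 equiv), CH2Cl2, 0 °C to rt. It sets out from 3 and comes back to the route at 6. The ene/[2,3] course is the same and gives the axial 7α-alcohol. New compounds on the way: none F0.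

Second is step 4. The rate gap between the two primary acetates may be too small, giving triol or unreacted 6. The fallback tells the two alcohols apart by size at the diol stage instead of by rate at the end.
- It sets out from 2. t-BuMe2SiCl (1.05 equiv) and imidazole in CH2Cl2 at −20 °C silylate only the open allylic C15–OH, giving agathadiol 15-O-tert-butyldimethylsilyl ether F1.
- Ac2O, pyridine and 4-(dimethylamino)pyridine give 19-acetoxy-15-silyloxylabda-8(17),13E-diene F2.
- The C7 hydroxylation of step 3, or its SeO2/t-BuOOH fallback, gives 19-acetoxy-15-silyloxylabda-8(17),13E-dien-7α-ol F3.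
- nBu4NF buffered with AcOH in THF at 0 °C removes the silyl group. The sequence comes back to the route at 7.

Third is step 1. The insoluble, hindered axial carboxylate may be reduced only sluggishly. The fallback presents a neutral ester to the hydride instead. It sets out from 1, where CH3I and K2CO3 in DMF at rt give methyl isocupressate F4. LiAlH4 in refluxing THF then reduces the ester, and the sequence comes back to the route at 2.

## Further compounds

F0 | step 3 | none | none
F1 | step 4 | agathadiol 15-O-tert-butyldimethylsilyl ether | C=C1CC[C@H]2[C@@](C)(CO)CCC[C@]2(C)[C@H]1CC/C(C)=C/CO[Si](C)(C)C(C)(C)C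
F2 | step 4 | 19-acetoxy-15-(tert-butyldimethylsilyloxy)labda-8(17),13E-diene | C=C1CC[C@H]2[C@@](C)(COC(C)=O)CCC[C@]2(C)[C@H]1CC/C(C)=C/CO[Si](C)(C)C(C)(C)C
F3 | step 4 | 19-acetoxy-15-(tert-butyldimethylsilyloxy)labda-8(17),13E-dien-7α-ol | C=C1[C@H](O)C[C@H]2[C@@](C)(COC(C)=O)CCC[C@]2(C)[C@H]1CC/C(C)=C/CO[Si](C)(C)C(C)(C)C
F4 | step 1 | methyl isocupressate | C=C1CC[C@H]2[C@@](C)(C(=O)OC)CCC[C@]2(C)[C@H]1CC/C(C)=C/CO
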